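The cedar run is the very flask you are asked about, followed so far, so open its ledger there, with substrate, the limiting reagent, as the account.

| setting | cedar | flask |
|---|---|---|
| substrate | 0.19 M | 0.19 M |
| enzyme | 19 µM | 19 µM |
| remark | the very flask that is asked about, followed so far |  |

- cedar (time / h: product / %, substrate / %): 0.200: 2.4, 97.2; 0.667: 8.2, 90.8; 1.00: 13.7, 85.4; 1.50: 16.6, 81.1; 2.50: 26.7, 71.5

(standard deviation of a reading: 1 percentage point)

- the numbers in the tables scatter by 1 percentage point (one standard deviation)
- no earlier run changes the charge of enzyme; that part of a forecast is a guess

- factor on the rate of making product when 20% of the substrate are converted if enzyme is charged twice over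
- factor on the rate when 20% of the substrate are converted if enzyme is charged at 2.0 µM instead

Of c(substrate) = 0.19 M charged, the last reading, at 2.50 h, books 71.5% as substrate and 26.7% as product. The 1.8 percentage points unbooked is what two readings of this scatter can leave, so I open no third account. Enzyme comes back from each turnover and stands outside this ledger.

Now work with the fraction left. If it shrinks by the same share each hour, that last reading gives a constant of 0.134 h⁻¹. The reading at 0.667 h gives 0.145 h⁻¹, a little higher, but inside the scatter. The mark of 20% then comes at 1.66 h: this is your time to the mark, the time the fraction left takes to fall to what the mark leaves. The rate there is the constant times the substrate left, 0.0204 M h⁻¹.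

My own reckoning goes further. If the fall keeps pace with the charge, doubling moves the mark to 0.831 h, and 2.0 µM moves it to 15.8 h. The rate factors equal the charge ratios only if the catalyst works as well at those times as at the cedar mark, and the cedar run stops at 2.50 h. So I commit to the times, and for the factors I take the charge ratios, 2 and 0.105, as a guess, because the cedar readings show no lean beyond their scatter. The forecast gives 2 and 0.105, since “the composition is the same in each case”.

The flask gives 2.29 and 0.0796, and it reaches the mark at 1.65 h with a rate of 0.0199 M h⁻¹.

    substrate + enzyme → product + enzyme, rate k1*[substrate]*[enzyme]/(1 + ([substrate]/Km1)) (21.0 mM, k = 76000 L mol⁻¹ h⁻¹)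
    enzyme ⇌ dormant form (K = 0.770, k = 0.230 h⁻¹)

Per unit of charge, the rate at the mark is 1.15 of the cedar flask's for the doubled charge and 0.756 for 2.0 µM. Your time to the mark, halved to 0.831 h, stands next to 0.800 h, where the cedar flask's catalyst is 85.0% enzyme, the rest dormant form. Scaled to 15.8 h, it lies past 8.00 h, where that share is 57.1%, and at 80.0 h it is 56.5%.

(The readings are calculated with made-up constants; noise was put on by code.)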